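**Retrosynthetic overview**

1. The target is a p-menthane ring carrying two 1-methyl-2-quinolinone units, each bound through C3 to a ring CH and through O4 to a fully substituted carbon: unit A closes the cis-fused 2,2-dimethyl-dihydropyran, unit B the bridged ether.
2. Last disconnection (unit A): the bond from C4 to the benzo ring is cut and the cyclohexane CH is moved from C3 back to C4. This turns the six-membered ring O–C(CH3)2–CH–CH–C3=C4 into the five-membered 2-alkylidene-tetrahydrofuran of an N-methylanilide (the enol ether of a γ-lactone).
3. Enabling feature: the enol-ether triad O4–C4=C3 of unit A, with O4 on C(CH3)2 and C3 on the ring-fusion CH. Once C3 carries a nucleofuge, the oxygen lone pair can push that CH from C4 to C3, so ring enlargement and quinolinone closure become one event.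
4. The γ-lactone comes from 1,2-transposition of the lactone of a Diels–Alder adduct between the 3-dienyl-4-methoxyquinolinone (unit B) and (5S)-5-menthyloxyfuranone, which sets the three contiguous CH centres all-cis; the bridged ether is closed by acid on the ring alkene.
5. Ring order: quinolinone B (bought) → cyclohexene + γ-lactone (Diels–Alder) → bridged dihydropyran (2-oxabicyclo[3.3.1]nonene) → transposed γ-lactone → pyridone ring of unit A + dimethyl-dihydropyran (key step).

Key step: step 11

Remark (assumption): 4-methoxy-1-methylquinolin-2(1H)-one and 5-hydroxyfuran-2(5H)-one are taken as catalogue compounds; the two quinolinone units are called A (fused to the dimethylpyran) and B (bridged).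

**Step 1**
Reactants: 1 4-methoxy-1-methylquinolin-2(1H)-one
Product: 2 3-iodo-4-methoxy-1-methylquinolin-2(1H)-one
Conditions: N-iodosuccinimide (1.1 equiv), CF3CO2H (10 mol %), MeCN, rt
Reagents that add atoms: N-iodosuccinimide, O=C1CCC(=O)N1I
Why: Electrophilic iodination should occur at C3, the nucleophilic α-carbon of the vinylogous ester (electrophilic substitution of an enol ether).

**Step 2**
Reactants: 2 3-iodo-4-methoxy-1-methylquinolin-2(1H)-one, 3 isoprene
Product: 4 4-methoxy-1-methyl-3-[(1E)-3-methylbuta-1,3-dien-1-yl]quinolin-2(1H)-one
Conditions: Pd(OAc)2 (5 mol %), P(o-tolyl)3 (10 mol %), Et3N (2 equiv), 3 (5 equiv), MeCN, 90 °C, sealed tube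
Reagents that add atoms: none
Why: Heck reaction: oxidative addition of the C–I bond to zerovalent palladium, insertion of the unsubstituted vinyl group of isoprene at its terminal carbon and β-hydride elimination should give the conjugated (E)-1-aryl-3-methylbutadiene.

**Step 3**
Reactants: 5 5-hydroxyfuran-2(5H)-one, 6 (1S,2R,5S)-menthol
Product: 7 (5S)-5-[(1S,2R,5S)-menthyloxy]furan-2(5H)-one
Conditions: p-TsOH (cat.), toluene, reflux with azeotropic removal of water; crystallisation from petroleum ether at −20 °C, mother liquor re-equilibrated with p-TsOH and crystallised again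
Reagents that add atoms: none
Why: Acid-catalysed acetalisation of the cyclic hemiacetal with the chiral alcohol; the acetal carbon epimerises under acid, so crystallisation should funnel the material into the single (5S) diastereomer (crystallisation-induced asymmetric transformation).

**Step 4**
Reactants: 4 4-methoxy-1-methyl-3-[(1E)-3-methylbuta-1,3-dien-1-yl]quinolin-2(1H)-one, 7 (5S)-5-[(1S,2R,5S)-menthyloxy]furan-2(5H)-one
Product: 8 all-cis 7-(4-methoxy-1-methyl-2-oxo-1,2-dihydroquinolin-3-yl)-5-methyl-3-[(1S,2R,5S)-menthyloxy]-3a,4,7,7a-tetrahydro-2-benzofuran-1(3H)-one (menthyloxy anti to the new ring)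
Conditions: toluene, 120 °C, sealed tube, BHT (cat.)
Reagents that add atoms: none
Why: Thermal Diels–Alder reaction: the diene should add to the butenolide face anti to the menthyloxy group through the endo transition state, its aryl-bearing terminus bonding to the α-carbon of the lactone (ortho/para regiochemistry, reinforced by the 3-methyl group), which sets the CH–aryl centre and both ring-fusion CH centres all-cis in the absolute sense fixed by the (5S) acetal.

**Step 5**
Reactants: 8 Diels–Alder adduct
Product: 10 all-cis 7-(4-methoxy-1-methyl-2-oxo-1,2-dihydroquinolin-3-yl)-5-methyl-3a,4,7,7a-tetrahydro-2-benzofuran-1(3H)-one, via hydroxy acid 9 (not isolated)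
Conditions: NaBH4 (2 equiv), NaOH (1 M), MeOH–H2O, 0 °C → rt; then HCl to pH 1, rt
Reagents that add atoms: none
Why: Hydroxide opens the acetal-lactone (pseudo-ester), the hemiacetal releases menthol as its aldehyde is reduced by borohydride, and acidification closes the γ-lactone (saponification, NaBH4 reduction, lactonisation) without touching a stereocentre.

**Step 6**
Reactants: 10 lactone with 4-methoxyquinolinone
Product: 11 all-cis 7-(4-hydroxy-1-methyl-2-oxo-1,2-dihydroquinolin-3-yl)-5-methyl-3a,4,7,7a-tetrahydro-2-benzofuran-1(3H)-one
Conditions: LiCl (5 equiv), DMF, 120 °C; dilute HCl work-up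
Reagents that add atoms: none
Why: SN2 demethylation of the vinylogous methyl ester by chloride (the 4-quinolinone oxide is a carboxylate-like leaving group), while the β-branched OCH2 of the lactone should be much slower to react.

**Step 7**
Reactants: 11 4-hydroxyquinolinone lactone
Product: 12 bridged ether lactone (O4 of quinolinone B bonded to the methyl-bearing ring carbon, 2-oxabicyclo[3.3.1]nonene fused at C3–C4 of the quinolinone; γ-lactone unchanged)
Conditions: CF3SO3H (10 mol %), CH2Cl2, 0 °C → rt
Reagents that add atoms: none
Why: Brønsted-acid Markovnikov hydroalkoxylation: the tertiary cation can be bridged only on the face that carries the quinolinone, so the CH–aryl centre sets the quaternary C–O stereocentre, and closure through O4 rather than the amide oxygen is the expected thermodynamic outcome for 1-methyl-4-hydroxy-2-quinolinones under reversible ionising conditions.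

**Step 8**
Reactants: 12 bridged ether lactone
Product: 13 diol (C(CH3)2OH on the CH next to the aryl-bearing CH, CH2OH on the neighbouring CH, cis)
Conditions: MeMgBr (3.5 equiv), THF, 0 °C → rt; aq. NH4Cl
Reagents that add atoms: methylmagnesium bromide, C[Mg]Br
Why: Double Grignard addition to the lactone carbonyl gives the tertiary carbinol that becomes the O–C(CH3)2 unit, the 4-alkoxy-2-quinolinone being inert at this temperature.

**Step 9**
Reactants: 13 diol
Product: 15 transposed γ-lactone (O–C(CH3)2 on the CH next to the aryl-bearing CH, C=O on the neighbouring ring-fusion CH, cis-fused), via hydroxy aldehyde 14 (not isolated)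
Conditions: TEMPO (20 mol %), PhI(OAc)2 (2.5 equiv), CH2Cl2, rt
Reagents that add atoms: none
Why: Oxidative lactonisation: only the primary alcohol is oxidised, the aldehyde is trapped by the tertiary hydroxyl as the lactol and this is oxidised to the γ-lactone, so the lactone carbonyl now sits on the ring-fusion CH that must end on C3 of quinolinone A.

**Step 10**
Reactants: 15 transposed γ-lactone, 16 N-methyl-N-phenylacetamide
Product: 18 (Z)-N-methyl-N-phenyl-2-(tetrahydrofuran-2-ylidene)acetamide derived from 15 (exocyclic C=C in place of the lactone C=O, amide cis to the ring oxygen), via hemiketal 17 (not isolated)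
Conditions: 16 (2.5 equiv), LiN(i-Pr)2 (2.5 equiv), THF, −78 °C; CeCl3 (2.5 equiv), −78 °C; 15, −78 → −20 °C; aq. NH4Cl; then PPTS (cat.), 4 Å molecular sieves, toluene, 60 °C
Reagents that add atoms: none
Why: Claisen-type addition of the weakly basic cerium amide enolate to the lactone (so the α-CH of the lactone is not epimerised) gives the hemiketal, and acid-catalysed dehydration should give the exocyclic vinylogous carbamate, mainly as the Z isomer.

**Step 11**
Reactants: 18 (Z)-enol ether anilide
Product: 20 target CNP0229685.5, via spiro iodane 19 (not isolated)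
Conditions: PhI(OCOCF3)2 (1.5 equiv), BF3·OEt2 (2 equiv), CH2Cl2, −30 °C → rt
Reagents that add atoms: none
Why: Proposed new method: the nucleophilic α-carbon of the enol ether attacks the BF3-activated λ3-iodane, the cyclic oxocarbenium ion is captured by an ortho carbon of the N-methylanilide (whose aryl group lies cis to the acyl chain) to give spiro iodane 19, and loss of iodobenzene, pushed by the ring-oxygen lone pair, moves the ring-fusion CH from the spiro carbon to the α-carbon, after which the six-membered oxocarbenium ion loses a proton to give the aromatic 4-alkoxy-2-quinolinone. The closest known reaction is the PhI(OCOCF3)2/BF3-mediated oxidative cyclisation of N-methyl-N-arylcinnamamides to 3-aryl-2-quinolinones with 1,2-aryl migration, together with the λ3-iodane ring expansions of alkylidenecycloalkanes; new here is that the migrating group is a ring alkyl carbon driven by an α-oxygen. Two rings close: the pyridone ring by six-membered Friedel–Crafts-type closure onto the oxocarbenium carbon, and the dimethyl-dihydropyran by enlargement of the tetrahydrofuran (five to six atoms) through the semipinacol 1,2-shift. No new stereocentre remains; the migrating CH keeps its configuration (suprafacial shift with retention), so the cis ring fusion from step 4 is carried into the pyran. The step needs carbon rather than oxygen or aryl migration: carbon migration leaves an oxocarbenium ion whereas oxygen migration would leave a far poorer cation, and reversible iodination should let the diastereomer whose C–I bond can lie anti to the ring C–C bond drain to product. Quinolinone B is fully substituted at C3 and both its ether carbons are fully substituted, so it should not be attacked.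

**Compound list**

1 | 4-methoxy-1-methylquinolin-2(1H)-one | COc1cc(=O)n(C)c2ccccc12 | starting material
2 | 3-iodo-4-methoxy-1-methylquinolin-2(1H)-one | COc1c(I)c(=O)n(C)c2ccccc12 | intermediate
3 | isoprene (2-methylbuta-1,3-diene) | C=CC(C)=C | starting material
4 | 4-methoxy-1-methyl-3-[(1E)-3-methylbuta-1,3-dien-1-yl]quinolin-2(1H)-one | COc1c(/C=C/C(C)=C)c(=O)n(C)c2ccccc12 | intermediate
5 | 5-hydroxyfuran-2(5H)-one (racemic) | OC1OC(=O)C=C1 | starting material
6 | (1S,2R,5S)-menthol, (+)-menthol | CC(C)[C@H]1CC[C@H](C)C[C@@H]1O | starting material
7 | (5S)-5-[(1S,2R,5S)-menthyloxy]furan-2(5H)-one | CC(C)[C@H]1CC[C@H](C)C[C@@H]1O[C@H]1OC(=O)C=C1 | intermediate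
8 | Diels–Alder adduct: all-cis 7-(4-methoxy-1-methyl-2-oxoquinolin-3-yl)-5-methyl-3-menthyloxy-3a,4,7,7a-tetrahydro-2-benzofuran-1(3H)-one, menthyloxy anti | COc1c([C@@H]3C=C(C)C[C@H]4[C@@H]3C(=O)O[C@@H]4O[C@H]5C[C@@H](C)CC[C@@H]5C(C)C)c(=O)n(C)c2ccccc12 | intermediate
9 | all-cis 6-(hydroxymethyl)-2-(4-methoxy-1-methyl-2-oxoquinolin-3-yl)-4-methylcyclohex-3-ene-1-carboxylic acid | COc1c([C@@H]3C=C(C)C[C@H](CO)[C@@H]3C(=O)O)c(=O)n(C)c2ccccc12 | intermediate (not isolated)
10 | all-cis 7-(4-methoxy-1-methyl-2-oxoquinolin-3-yl)-5-methyl-3a,4,7,7a-tetrahydro-2-benzofuran-1(3H)-one | COc1c([C@@H]3C=C(C)C[C@H]4[C@@H]3C(=O)OC4)c(=O)n(C)c2ccccc12 | intermediate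
11 | 4-hydroxyquinolinone analogue of 10 | Oc1c([C@@H]3C=C(C)C[C@H]4[C@@H]3C(=O)OC4)c(=O)n(C)c2ccccc12 | intermediate
12 | bridged ether lactone (O4 of quinolinone B on the methyl-bearing carbon; lactone C=O on the CH next to the aryl-bearing CH) | O=C1OC[C@H]2C[C@]3(C)C[C@H]([C@@H]12)c1c(c2ccccc2n(C)c1=O)O3 | intermediate
13 | diol from 12 (tertiary carbinol and cis CH2OH) | CC(C)(O)[C@H]2[C@@H](CO)C[C@]1(C)C[C@H]2c2c(c3ccccc3n(C)c2=O)O1 | intermediate
14 | hydroxy aldehyde (CHO in place of CH2OH of 13) | CC(C)(O)[C@H]2[C@@H](C=O)C[C@]1(C)C[C@H]2c2c(c3ccccc3n(C)c2=O)O1 | intermediate (not isolated)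
15 | transposed cis-fused γ-lactone (O–C(CH3)2 next to the aryl-bearing CH) | O=C1OC(C)(C)[C@H]2[C@@H]1C[C@]1(C)C[C@H]2c2c(c3ccccc3n(C)c2=O)O1 | intermediate
16 | N-methyl-N-phenylacetamide | CC(=O)N(C)c1ccccc1 | starting material
17 | hemiketal: 2-hydroxy-2-[2-(N-methylanilino)-2-oxoethyl]tetrahydrofuran from 15 (one anomer drawn) | O[C@]1(CC(=O)N(C)c3ccccc3)OC(C)(C)[C@H]2[C@@H]1C[C@]1(C)C[C@H]2c2c(c3ccccc3n(C)c2=O)O1 | intermediate (not isolated)
18 | (Z)-enol ether anilide (2-alkylidene-tetrahydrofuran, amide cis to ring oxygen) | CN(c1ccccc1)C(=O)/C=C1\OC(C)(C)[C@H]2[C@@H]1C[C@]1(C)C[C@H]2c2c(c3ccccc3n(C)c2=O)O1 | intermediate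
19 | spiro λ3-iodane: 1-methyl-3-[phenyl(trifluoroacetoxy)-λ3-iodanyl]-3,4-dihydroquinolin-2(1H)-one whose C4 is the spiro carbon of the tetrahydrofuran | CN1C(=O)[C@@H](I(c2ccccc2)OC(=O)C(F)(F)F)[C@@]2(OC(C)(C)[C@H]3[C@@H]2C[C@]2(C)C[C@H]3c3c(c4ccccc4n(C)c3=O)O2)c2ccccc12 | intermediate (not isolated)
20 | target CNP0229685.5 | Cn1c(=O)c2c(c3ccccc31)OC(C)(C)[C@H]1[C@@H]2C[C@]2(C)C[C@H]1c1c(c3ccccc3n(C)c1=O)O2 | target

**Count and risks**

Total step count: 11. Longest linear sequence: 10 steps (steps 1, 2, 4 to 11; step 3 is the side branch).

Steps most likely to fail: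

1. Step 11 (proposed new method). The α-iodanyl oxocarbenium ion may be captured by trifluoroacetate before the anilide ring closes. The unproductive spiro diastereomer may shift its ring oxygen instead of the ring carbon. The Lewis acid may ionise the tertiary enol ether. Fallback with known reaction types, from 18 back to 20, the same ring enlargement in three separate operations. CF3SO3H (1.1 equiv) in CH2Cl2 at −20 °C protonates the enol ether at its α-carbon, and the cyclic oxocarbenium ion is captured by the anilide ring (the ring closure of the Knorr quinolinone synthesis, stopped at the spiro stage because the ether oxygen is held in the five-membered ring) to give spiro ether F1. LiN(i-Pr)2 in THF at −78 °C followed by N-bromosuccinimide brominates the lactam α-carbon to give bromide F2, whose α-centre can be equilibrated through the enolate until the C–Br bond lies anti to the ring C–C bond. AgOSO2CF3 with 2,6-di-tert-butylpyridine in CH2Cl2 then removes bromide and triggers the silver-assisted semipinacol 1,2-shift of the ring-fusion carbon; loss of a proton from the six-membered oxocarbenium ion gives 20.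

2. Step 4. Cycloaddition at the hindered aryl-bearing diene terminus may be slow, so that diene dimerisation competes and endo and facial control erode at the temperature needed. Fallback from 4 back to 10: catalyst-controlled cycloaddition of 4 with unsubstituted furan-2(5H)-one, using the AlBr3 complex of (R)-3,3-diphenyl-1-(2-methylphenyl)tetrahydro-1H,3H-pyrrolo[1,2-c][1,3,2]oxazaborole (or its enantiomer, whichever matches the required sense) in CH2Cl2 at −40 °C. This should give lactone 10 directly and make 7, 8 and step 5 unnecessary; it makes no new compound (F0).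

3. Step 7. The tertiary cation may be closed by the amide oxygen (linear 2-alkoxy-4-quinolinone) without reverting, or the double bond may migrate before closure. Fallback from 10 back to 12. Mukaiyama-type hydration of the ring alkene of 10 (Fe(acac)3, iron tris(acetylacetonate), PhSiH3, O2, EtOH) gives tertiary alcohol F3; the epimer with hydroxyl cis to the quinolinone is the productive one, and the other is recycled to 10 by acid dehydration. KN(SiMe3)2 in THF then closes the bridged ether by addition–elimination at C4 of the vinylogous ester with loss of methoxide, which fixes the O4 connectivity by the position of the leaving group and makes step 6 unnecessary.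

**Further compounds**

F1 | step 11 | spiro ether: 1-methyl-3,4-dihydroquinolin-2(1H)-one spiro-fused at C4 to the tetrahydrofuran of 15 | CN1C(=O)C[C@@]2(OC(C)(C)[C@H]3[C@@H]2C[C@]2(C)C[C@H]3c3c(c4ccccc4n(C)c3=O)O2)c2ccccc12
F2 | step 11 | 3-bromo derivative of F1 (C–Br anti to the ring C–C bond) | CN1C(=O)[C@@H](Br)[C@@]2(OC(C)(C)[C@H]3[C@@H]2C[C@]2(C)C[C@H]3c3c(c4ccccc4n(C)c3=O)O2)c2ccccc12
F0 | step 4 | none | none
F3 | step 7 | tertiary alcohol from hydration of 10 (hydroxyl cis to the quinolinone) | COc1c([C@@H]3C[C@](C)(O)C[C@H]4[C@@H]3C(=O)OC4)c(=O)n(C)c2ccccc12
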